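**Assumptions (one line each)**
- The target has no stereocentres, so "single enantiomer" is taken to mean the single (Z)-isomer of the exocyclic C5=CH double bond (ring O and 4-hydroxyphenyl cis), as the SMILES specifies.
- 3′,5′-Dibromo-4′-methoxyacetophenone (4) is taken as a purchasable catalogue compound; if not, it is one MeI/K2CO3 methylation from the commercial 4′-hydroxy analogue.

**Retrosynthetic overview**
1. Cadiolide A ⇐ its tri-O-methyl ether by global ArO–Me cleavage; all four Br atoms are bought in the building blocks, so no selective bromination is needed.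
2. The (Z)-benzylidene C5=CH ⇐ vinylogous Knoevenagel condensation of a 3-aroyl-4-aryl-2(5H)-furanone with 4-methoxybenzaldehyde.
3. The butenolide (the only ring formed) ⇐ O-acylation of an α-hydroxy ketone by an aroylketene (O1–C2), then intramolecular Knoevenagel condensation (C3=C4).
4. Aroylketene ⇐ acyl Meldrum's acid ⇐ 3,5-dibromo-4-methoxybenzoic acid; α-hydroxy ketone ⇐ 3′,5′-dibromo-4′-methoxyacetophenone.

**Forward route**

Step 1
Reactants: 1, 3,5-dibromo-4-methoxybenzoic acid; 2, Meldrum's acid (2,2-dimethyl-1,3-dioxane-4,6-dione)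
Product: 3, 5-[(3,5-dibromo-4-methoxyphenyl)(hydroxy)methylidene]-2,2-dimethyl-1,3-dioxane-4,6-dione (acyl Meldrum's acid, enol form; used crude after acid wash)
Conditions: EDC·HCl (1.3 equiv), DMAP (2 equiv), CH2Cl2, 0 °C → rt, 16 h
Reagents that add atoms: none besides reactant 2 (Meldrum's acid, CC1(C)OC(=O)CC(=O)O1)
Why: Carbodiimide/DMAP C-acylation of Meldrum's acid by an unhindered benzoic acid (2,6-positions are H) gives the stable enolised acyl Meldrum's acid, a masked aroylketene; ArBr and ArOMe are inert.

Step 2
Reactants: 4, 1-(3,5-dibromo-4-methoxyphenyl)ethan-1-one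
Product: 5, 1-(3,5-dibromo-4-methoxyphenyl)-2-hydroxyethan-1-one
Conditions: PhI(OCOCF3)2 (2 equiv), TFA (2 equiv), MeCN–H2O 5:1, reflux, 3 h
Reagents that add atoms: water, O (supplies the new hydroxyl oxygen)
Why: Hypervalent-iodine α-hydroxylation of an aryl methyl ketone under acidic conditions (enol attacks I(III), water displaces PhI); the dibromo-acyl-anisole ring is too deactivated to be oxidised.

Step 3
Reactants: 3 (1.2 equiv), acyl Meldrum's acid; 5, α-hydroxy ketone
Product: 6, 3-(3,5-dibromo-4-methoxybenzoyl)-4-(3,5-dibromo-4-methoxyphenyl)furan-2(5H)-one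
Conditions: PhMe, 110 °C, 1 h (−acetone, −CO2); then Et3N (1.5 equiv), 110 °C, 2 h
Reagents that add atoms: none
Why: Thermolysis of 3 gives the aroylketene, which the primary OH of 5 traps as the phenacyl β-keto ester. Et3N then enolises the doubly activated CH2 (far more acidic than the phenacyl CH2), which closes onto the aryl ketone in an intramolecular Knoevenagel condensation and dehydrates to the conjugated butenolide with the correct 3-aroyl/4-aryl regiochemistry.

Step 4
Reactants: 6, butenolide; 7, 4-methoxybenzaldehyde (1.5 equiv)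
Product: 8, (5Z)-3-(3,5-dibromo-4-methoxybenzoyl)-4-(3,5-dibromo-4-methoxyphenyl)-5-[(4-methoxyphenyl)methylidene]furan-2(5H)-one
Conditions: piperidine (0.5 equiv), MeOH/CH2Cl2, rt, 16 h, dark
Reagents that add atoms: none besides reactant 7 (4-methoxybenzaldehyde, COc1ccc(C=O)cc1)
Why: Vinylogous Knoevenagel (aldol–E1cB) condensation at the only acidic site, C5–H2, activated through C3=C4 by the lactone and 3-aroyl carbonyls. Reversible elimination gives the thermodynamic Z-alkene, with the aryl syn to the ring O and away from the C4 aryl (the E isomer suffers severe A(1,3) strain).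

Step 5
Reactants: 8, tri-O-methyl cadiolide A
Product: 9, cadiolide A, (5Z)-3-(3,5-dibromo-4-hydroxybenzoyl)-4-(3,5-dibromo-4-hydroxyphenyl)-5-[(4-hydroxyphenyl)methylidene]furan-2(5H)-one
Conditions: BBr3 (10 equiv, 1 M in CH2Cl2), CH2Cl2, −78 °C → rt, 16 h; ice–H2O quench; dark
Reagents that add atoms: none (three CH3 groups removed; phenolic H from aqueous work-up)
Why: Lewis-acid aryl methyl ether cleavage (excess reagent covers coordination to the lactone and ketone); lactone, diaryl ketone, ArBr and the enol-lactone alkene tolerate BBr3, and the Z-alkene is the thermodynamic isomer so it is not scrambled.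

**Compound list**
1 | 3,5-dibromo-4-methoxybenzoic acid | COc1c(Br)cc(cc1Br)C(=O)O | starting material
2 | Meldrum's acid | CC1(C)OC(=O)CC(=O)O1 | starting material
3 | 5-[(3,5-dibromo-4-methoxyphenyl)(hydroxy)methylidene]-2,2-dimethyl-1,3-dioxane-4,6-dione | COc1c(Br)cc(cc1Br)C(O)=C1C(=O)OC(C)(C)OC1=O | intermediate
4 | 1-(3,5-dibromo-4-methoxyphenyl)ethan-1-one | COc1c(Br)cc(cc1Br)C(C)=O | starting material
5 | 1-(3,5-dibromo-4-methoxyphenyl)-2-hydroxyethan-1-one | COc1c(Br)cc(cc1Br)C(=O)CO | intermediate
6 | 3-(3,5-dibromo-4-methoxybenzoyl)-4-(3,5-dibromo-4-methoxyphenyl)furan-2(5H)-one | COc1c(Br)cc(cc1Br)C(=O)C1=C(COC1=O)c1cc(Br)c(OC)c(Br)c1 | intermediate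
7 | 4-methoxybenzaldehyde | COc1ccc(C=O)cc1 | starting material
8 | (5Z)-tri-O-methyl cadiolide A | O=C1O/C(=C\c2ccc(OC)cc2)C(c2cc(Br)c(OC)c(Br)c2)=C1C(=O)c1cc(Br)c(OC)c(Br)c1 | intermediate
9 | cadiolide A | O=C1O/C(=C\c2ccc(O)cc2)C(c2cc(Br)c(O)c(Br)c2)=C1C(=O)c1cc(Br)c(O)c(Br)c1 | target

**Totals**
- Total step count: 5.
- Longest linear sequence: 4 steps (1 → 3 → 6 → 8 → 9, or 4 → 5 → 6 → 8 → 9).
- Steps 3 and 4 can be telescoped in one pot by adding 7 and piperidine to the cooled Et3N/toluene mixture, but the route as committed isolates 6.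

**Three steps most likely to fail, with fallbacks**
1. Step 3 (ketene trapping and cyclisation). Risks are ketene dimerisation, decarboxylation to the acetophenone, and self-condensation of 5. Fallback: make 6 by a different ring construction. Prepare the ynone 1,3-bis(3,5-dibromo-4-methoxyphenyl)prop-2-yn-1-one, run a Diels–Alder/retro-Diels–Alder with 5-ethoxy-4-methyloxazole (−MeCN) to the 2-ethoxy-3-aroyl-4-arylfuran, and hydrolyse with acid to 6.
2. Step 2 (direct α-hydroxylation). Risks are over-oxidation to the glyoxal or acid, and low conversion. Fallback: halogenation/substitution instead of I(III) oxidation. α-Brominate 4 (CuBr2, EtOAc/CHCl3, reflux), then displace with sodium formate and hydrolyse in situ (HCO2Na, EtOH/H2O, reflux) to 5.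
3. Step 5 (triple demethylation). Risks are incomplete cleavage of the hindered 2,6-dibromoanisoles and loss of the polar polyphenol on isolation. Fallback: change the protecting-group plan. Run the same sequence with isopropyl ethers (from 3,5-dibromo-4-hydroxybenzoic acid, 3′,5′-dibromo-4′-hydroxyacetophenone and 4-isopropoxybenzaldehyde) and unmask with BCl3 at −78 → 0 °C.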